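Azulene numbering is used: C1–C3, C3a and C8a form the five-membered ring (C3 is the carbinol carbon with the isopropyl group), and C4 (ester carbon) to C8 complete the seven-membered ring (C6 carries the vinylic methyl).
The ester is attached last; the C4 carbinol comes from a hydroxyl-directed reduction of a C4 ketone, C3a–H from hydrogen-bond-controlled equilibration next to that ketone, and the angular C8a methyl from cuprate addition to a C3a=C8a enone.
The seven-membered ring is made by a (4+3) annulation that joins C4–C5 and C7–C8 in one flask: a siloxy diene C4=C3a–C8a=C8 plus a 2-(silylmethyl)allyl cation C5–C6–C7, whose exocyclic methylene later becomes the C6 methyl.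
Enabling feature: C4, C3a, C8a and C8 are contiguous and the two middle atoms are shared with the five-membered ring, so they can be presented as an s-cis-locked 1,2-dialkylidenecyclopentane, the silyl dienol ether of a 2-methylcyclopent-1-ene-1-carbaldehyde (formyl carbon = C4, γ-methyl = C8); C5–C6(Me)–C7 is an isobutenyl unit, i.e. a 2-substituted allyl cation.
That aldehyde is the ozonolysis/aldol ring-contraction product of (S)-terpinen-4-ol, all ten carbons of which are kept (its carbinol carbon is C3, its ring methyl becomes ring carbon C8); the five-membered ring is formed first, the seven-membered ring second.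

Key step: step 5

Assumption: (S)-(+)-terpinen-4-ol is taken as a commercial monoterpene alcohol of high enantiomeric purity; a lot of lower purity would be upgraded by recrystallisation of a later crystalline intermediate.

Step 1
Reactants: 1 (S)-(+)-terpinen-4-ol
Product: 2 triethyl{[(1S)-4-methyl-1-(propan-2-yl)cyclohex-3-en-1-yl]oxy}silane
Conditions: TESOTf, 2,6-lutidine, CH2Cl2, 0 °C to rt
Reagents that add atoms: triethylsilyl trifluoromethanesulfonate, CC[Si](CC)(CC)OS(=O)(=O)C(F)(F)F
Why: Silylation of the hindered tertiary alcohol with a silyl triflate and a hindered pyridine base is routine and should give the TES ether, which blocks retro-aldol cleavage and hemiketal formation in steps 2 to 7, and the future C3 stereocentre is not touched.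

Step 2
Reactants: 2 triethyl{[(1S)-4-methyl-1-(propan-2-yl)cyclohex-3-en-1-yl]oxy}silane
Product: 4 (3S)-6-oxo-3-(propan-2-yl)-3-[(triethylsilyl)oxy]heptanal, via ozonide 3 (not isolated)
Conditions: O3, CH2Cl2, −78 °C; then PPh3, −78 °C to rt
Reagents that add atoms: ozone, [O-][O+]=O
Why: Ozonolysis with reductive work-up cleaves the only C=C bond of 2 to a methyl ketone and an aldehyde without touching the silyl ether or the quaternary stereocentre.

Step 3
Reactants: 4 (3S)-6-oxo-3-(propan-2-yl)-3-[(triethylsilyl)oxy]heptanal
Product: 6 (5R)-2-methyl-5-(propan-2-yl)-5-[(triethylsilyl)oxy]cyclopent-1-ene-1-carbaldehyde, via aldol 5 (not isolated)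
Conditions: Bn2NH·CF3CO2H (0.3 equiv), benzene, 50 °C
Reagents that add atoms: none
Why: Ammonium-salt-catalysed intramolecular aldol condensation, in which the enamine of the aldehyde attacks the methyl ketone in a 5-exo-trig closure and water is lost, should give the tetrasubstituted cyclopentene carbaldehyde as in the classical ring contraction of cyclohexene-derived keto aldehydes, the weakly acidic medium being chosen to spare the β-silyloxy group, and no new stereocentre remains.

Step 4
Reactants: 6 (5R)-2-methyl-5-(propan-2-yl)-5-[(triethylsilyl)oxy]cyclopent-1-ene-1-carbaldehyde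
Product: 7 triethyl{[(1R,2Z)-3-methylidene-1-(propan-2-yl)-2-{[(trimethylsilyl)oxy]methylidene}cyclopentyl]oxy}silane
Conditions: TMSOTf, Et3N, Et2O, −78 °C to 0 °C
Reagents that add atoms: trimethylsilyl trifluoromethanesulfonate, C[Si](C)(C)OS(=O)(=O)C(F)(F)F
Why: Soft enolisation of the enal (O-silylation, then amine deprotonation) is a vinylogous silyl enol ether formation in which the γ-methyl group, cis to the formyl group and the least hindered γ-position, should be deprotonated under kinetic control to give the s-cis-locked exocyclic diene, the Z enol ether geometry following from the s-trans enal conformer.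

Step 5
Reactants: 7 triethyl{[(1R,2Z)-3-methylidene-1-(propan-2-yl)-2-{[(trimethylsilyl)oxy]methylidene}cyclopentyl]oxy}silane; 8 2-[(trimethylsilyl)methyl]prop-2-en-1-ol
Product: 11 (3R)-6-methylidene-3-(propan-2-yl)-3-[(triethylsilyl)oxy]-1,2,3,4,5,6,7,8-octahydroazulen-4-ol (C4 epimers), via allyl triflate 9 (not isolated), via annulated trimethylsilyl ether 10 (not isolated)
Conditions: 8, Tf2O, 2,6-di-tert-butyl-4-methylpyridine, CH2Cl2, −78 °C; then 7, −78 °C to −40 °C; then K2CO3, MeOH, 0 °C
Reagents that add atoms: none
Why: The allyl triflate 9 formed in the flask is a 2-(silylmethyl)allyl cation equivalent that should be captured at C8, the unhindered γ-terminus of the s-cis-locked siloxy diene 7, to give an O-silyl oxocarbenium ion in which C4 and the pendant allylsilane are held cis on the C3a=C8a bond; the allylsilane terminus then adds to C4 and loses the trimethylsilyl group to leave the exocyclic C6 methylene, so that C7–C8 and C4–C5 are both made in one flask. The closest known reaction type is the (4+3) cycloaddition of 2-[(trimethylsilyl)methyl]allyl cations with conjugated dienes, here in its stepwise limit of a vinylogous Mukaiyama alkylation followed by an intramolecular Hosomi–Sakurai reaction. The seven-membered ring is closed by attack of the allylsilane terminus C5 on the oxocarbenium carbon C4 (exo with respect to the C=O bond, endo with respect to the allylsilane double bond), whereas the alternative conjugate closure at C8a would be a 5-endo-trig attack on a fully substituted carbon and should not compete. The only new stereocentre, C4, is expected as a mixture because the substrate offers no strong facial bias, and this is tolerated since step 6 converts C4 into a ketone. The selectivities that matter are γ- over α-attack of the dienol ether, secured by the quaternary C3 next to C3a, and capture of 9 by 7 in preference to self-condensation of 9, secured by adding 7 to the preformed triflate at −78 °C with a hindered, non-nucleophilic base. Mild methanolysis then cleaves only the secondary trimethylsilyl ether and leaves the tertiary triethylsilyl ether in place.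

Step 6
Reactants: 11 (3R)-6-methylidene-3-(propan-2-yl)-3-[(triethylsilyl)oxy]-1,2,3,4,5,6,7,8-octahydroazulen-4-ol (C4 epimers)
Product: 12 (3R)-6-methylidene-3-(propan-2-yl)-3-[(triethylsilyl)oxy]-2,3,5,6,7,8-hexahydroazulen-4(1H)-one
Conditions: Dess–Martin periodinane, pyridine, CH2Cl2, 0 °C to rt
Reagents that add atoms: none
Why: Dess–Martin oxidation of the only free hydroxyl (secondary, allylic) under buffered, non-enolising conditions should give the C4 ketone conjugated with C3a=C8a while the exocyclic C6 methylene stays out of conjugation, and both C4 epimers converge on one compound.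

Step 7
Reactants: 12 (3R)-6-methylidene-3-(propan-2-yl)-3-[(triethylsilyl)oxy]-2,3,5,6,7,8-hexahydroazulen-4(1H)-one
Product: 14 (3R,8aS)-8a-methyl-6-methylidene-3-(propan-2-yl)-3-[(triethylsilyl)oxy]-2,3,3a,5,6,7,8,8a-octahydroazulen-4(1H)-one (C3a epimers), via lithium enolate 13 (not isolated)
Conditions: Me2CuLi (from MeLi and CuI), Et2O, −78 °C to −30 °C; then aq NH4Cl, −78 °C
Reagents that add atoms: lithium dimethylcuprate Me2CuLi, [Li+].C[Cu-]C
Why: Gilman cuprate conjugate addition to the only conjugated alkene should set the quaternary C8a centre, the methyl group entering anti to the isopropyl group that allylic 1,2-strain with the C4 carbonyl forces into the pseudoaxial position on the lower face of the cyclopentene, while C3a is protonated without control and is corrected in step 9.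

Step 8
Reactants: 14 (3R,8aS)-8a-methyl-6-methylidene-3-(propan-2-yl)-3-[(triethylsilyl)oxy]-2,3,3a,5,6,7,8,8a-octahydroazulen-4(1H)-one (C3a epimers)
Product: 15 (3R,8aS)-3-hydroxy-8a-methyl-6-methylidene-3-(propan-2-yl)-2,3,3a,5,6,7,8,8a-octahydroazulen-4(1H)-one (C3a epimers)
Conditions: HF·pyridine, pyridine, THF, 0 °C to rt
Reagents that add atoms: none
Why: Fluoride-mediated desilylation under buffered, weakly acidic conditions frees the tertiary hydroxyl without forming an alkoxide, so that retro-aldol opening of the β-hydroxy ketone is avoided, and no stereocentre is affected.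

Step 9
Reactants: 15 (3R,8aS)-3-hydroxy-8a-methyl-6-methylidene-3-(propan-2-yl)-2,3,3a,5,6,7,8,8a-octahydroazulen-4(1H)-one (C3a epimers)
Product: 16 (3R,3aR,8aS)-3-hydroxy-6,8a-dimethyl-3-(propan-2-yl)-2,3,3a,7,8,8a-hexahydroazulen-4(1H)-one
Conditions: DBU, toluene, rt to 50 °C
Reagents that add atoms: none
Why: Amidine-mediated enolisation moves the exocyclic alkene into conjugation (deconjugated-to-conjugated enone isomerisation through the dienolate) and equilibrates the α-centre C3a, where the trans-fused epimer should prevail in the aprotic medium because only it can hold the intramolecular O–H···O=C hydrogen bond between the C3 hydroxyl and the C4 carbonyl and keeps the carbonyl branch anti to the isopropyl group.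

Step 10
Reactants: 16 (3R,3aR,8aS)-3-hydroxy-6,8a-dimethyl-3-(propan-2-yl)-2,3,3a,7,8,8a-hexahydroazulen-4(1H)-one
Product: 17 (3R,3aS,4S,8aS)-6,8a-dimethyl-3-(propan-2-yl)-1,2,3,3a,4,7,8,8a-octahydroazulene-3,4-diol
Conditions: Me4NBH(OAc)3, MeCN/AcOH (1:1), −30 °C to −10 °C
Reagents that add atoms: none
Why: Evans–Saksena hydroxyl-directed reduction, in which the acetoxyborohydride is bound to the tertiary C3 hydroxyl with boron anti to the isopropyl group and delivers hydride intramolecularly to the carbonyl face that the angular methyl group shields from external reagents, should give the (4S) allylic alcohol with oxygen cis to H-3a and leave the C5=C6 bond alone.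

Step 11
Reactants: 17 (3R,3aS,4S,8aS)-6,8a-dimethyl-3-(propan-2-yl)-1,2,3,3a,4,7,8,8a-octahydroazulene-3,4-diol; 18 4-(acetyloxy)benzoyl chloride
Product: 19 (3R,3aS,4S,8aS)-3-hydroxy-6,8a-dimethyl-3-(propan-2-yl)-1,2,3,3a,4,7,8,8a-octahydroazulen-4-yl 4-(acetyloxy)benzoate
Conditions: pyridine, DMAP (0.1 equiv), CH2Cl2, 0 °C to rt
Reagents that add atoms: none
Why: DMAP-catalysed acylation with the acid chloride should esterify only the secondary allylic hydroxyl, the tertiary hydroxyl being inert under these conditions and the phenol being masked as its acetate, and no stereocentre changes.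

Step 12
Reactants: 19 (3R,3aS,4S,8aS)-3-hydroxy-6,8a-dimethyl-3-(propan-2-yl)-1,2,3,3a,4,7,8,8a-octahydroazulen-4-yl 4-(acetyloxy)benzoate
Product: 20 (3R,3aS,4S,8aS)-3-hydroxy-6,8a-dimethyl-3-(propan-2-yl)-1,2,3,3a,4,7,8,8a-octahydroazulen-4-yl 4-hydroxybenzoate (target, CNP0323098.1)
Conditions: pyrrolidine, CH2Cl2, 0 °C
Reagents that add atoms: none
Why: Aminolysis of the aryl acetate, an activated ester, is much faster than attack on the hindered secondary alkyl benzoate, so the phenol should be released selectively to give the target with all four stereocentres intact.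

Compound list
1 | (S)-(+)-terpinen-4-ol, (1S)-4-methyl-1-(propan-2-yl)cyclohex-3-en-1-ol | CC1=CC[C@](O)(C(C)C)CC1 | starting material
2 | triethyl{[(1S)-4-methyl-1-(propan-2-yl)cyclohex-3-en-1-yl]oxy}silane | CC1=CC[C@](O[Si](CC)(CC)CC)(C(C)C)CC1 | intermediate
3 | secondary ozonide (1,2,4-trioxolane) of 2, diastereomer mixture at the trioxolane carbons | CC12CC[C@@](O[Si](CC)(CC)CC)(C(C)C)CC(OO1)O2 | intermediate
4 | (3S)-6-oxo-3-(propan-2-yl)-3-[(triethylsilyl)oxy]heptanal | O=CC[C@](O[Si](CC)(CC)CC)(C(C)C)CCC(C)=O | intermediate
5 | (5R)-2-hydroxy-2-methyl-5-(propan-2-yl)-5-[(triethylsilyl)oxy]cyclopentane-1-carbaldehyde, aldol, mixture at C1 and C2 | O=CC1C(C)(O)CC[C@@]1(O[Si](CC)(CC)CC)C(C)C | intermediate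
6 | (5R)-2-methyl-5-(propan-2-yl)-5-[(triethylsilyl)oxy]cyclopent-1-ene-1-carbaldehyde | O=CC1=C(C)CC[C@@]1(O[Si](CC)(CC)CC)C(C)C | intermediate
7 | triethyl{[(1R,2Z)-3-methylidene-1-(propan-2-yl)-2-{[(trimethylsilyl)oxy]methylidene}cyclopentyl]oxy}silane (siloxy group trans to the ring methylidene carbon) | C[Si](C)(C)O/C=C1/C(=C)CC[C@@]1(O[Si](CC)(CC)CC)C(C)C | intermediate
8 | 2-[(trimethylsilyl)methyl]prop-2-en-1-ol | C=C(CO)C[Si](C)(C)C | starting material
9 | 2-[(trimethylsilyl)methyl]prop-2-en-1-yl trifluoromethanesulfonate | C=C(C[Si](C)(C)C)COS(=O)(=O)C(F)(F)F | intermediate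
10 | trimethylsilyl ether of 11, (3R)-6-methylidene-3-(propan-2-yl)-3-[(triethylsilyl)oxy]-4-[(trimethylsilyl)oxy]-1,2,3,4,5,6,7,8-octahydroazulene, C4 epimers | C[Si](C)(C)OC1CC(=C)CCC2=C1[C@](O[Si](CC)(CC)CC)(C(C)C)CC2 | intermediate
11 | (3R)-6-methylidene-3-(propan-2-yl)-3-[(triethylsilyl)oxy]-1,2,3,4,5,6,7,8-octahydroazulen-4-ol, C4 epimers | OC1CC(=C)CCC2=C1[C@](O[Si](CC)(CC)CC)(C(C)C)CC2 | intermediate
12 | (3R)-6-methylidene-3-(propan-2-yl)-3-[(triethylsilyl)oxy]-2,3,5,6,7,8-hexahydroazulen-4(1H)-one | O=C1CC(=C)CCC2=C1[C@](O[Si](CC)(CC)CC)(C(C)C)CC2 | intermediate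
13 | lithium C4-enolate of 14 (C4=C3a enolate) | C=C1CC([O-])=C2[C@@](C)(CC1)CC[C@@]2(O[Si](CC)(CC)CC)C(C)C.[Li+] | intermediate
14 | (3R,8aS)-8a-methyl-6-methylidene-3-(propan-2-yl)-3-[(triethylsilyl)oxy]-2,3,3a,5,6,7,8,8a-octahydroazulen-4(1H)-one, C3a epimers | C=C1CC(=O)C2[C@@](C)(CC1)CC[C@@]2(O[Si](CC)(CC)CC)C(C)C | intermediate
15 | (3R,8aS)-3-hydroxy-8a-methyl-6-methylidene-3-(propan-2-yl)-2,3,3a,5,6,7,8,8a-octahydroazulen-4(1H)-one, C3a epimers | C=C1CC(=O)C2[C@@](C)(CC1)CC[C@@]2(O)C(C)C | intermediate
16 | (3R,3aR,8aS)-3-hydroxy-6,8a-dimethyl-3-(propan-2-yl)-2,3,3a,7,8,8a-hexahydroazulen-4(1H)-one (trans ring fusion) | CC1=CC(=O)[C@@H]2[C@@](C)(CC1)CC[C@@]2(O)C(C)C | intermediate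
17 | (3R,3aS,4S,8aS)-6,8a-dimethyl-3-(propan-2-yl)-1,2,3,3a,4,7,8,8a-octahydroazulene-3,4-diol | CC1=C[C@H](O)[C@@H]2[C@@](C)(CC1)CC[C@@]2(O)C(C)C | intermediate
18 | 4-(acetyloxy)benzoyl chloride | CC(=O)Oc1ccc(cc1)C(Cl)=O | starting material
19 | (3R,3aS,4S,8aS)-3-hydroxy-6,8a-dimethyl-3-(propan-2-yl)-1,2,3,3a,4,7,8,8a-octahydroazulen-4-yl 4-(acetyloxy)benzoate | CC1=C[C@H](OC(=O)c2ccc(OC(C)=O)cc2)[C@@H]2[C@@](C)(CC1)CC[C@@]2(O)C(C)C | intermediate
20 | (3R,3aS,4S,8aS)-3-hydroxy-6,8a-dimethyl-3-(propan-2-yl)-1,2,3,3a,4,7,8,8a-octahydroazulen-4-yl 4-hydroxybenzoate | CC1=C[C@H](OC(=O)c2ccc(O)cc2)[C@@H]2[C@@](C)(CC1)CC[C@@]2(O)C(C)C | target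

Total step count: 12. Longest linear sequence: 12 steps (1 to 20); 8 and 18 are commercial and enter in steps 5 and 11.

Steps most likely to fail

Step 5 (key annulation). The bifunctional triflate 9 may be consumed by self-condensation, the dienol ether may be protonated by the pyridinium salt, or the silyl group may be lost after the first C–C bond so that ring closure does not follow. The fallback sets out from 7 and makes the two bonds in separate flasks. Compound 7 would be alkylated at C8 with commercial 2-(chloromethyl)-3-(trimethylsilyl)prop-1-ene under AgOTf promotion (silver-assisted vinylogous alkylation of a silyl dienol ether) and hydrolysed on work-up to the open-chain enal (5R)-5-(propan-2-yl)-5-[(triethylsilyl)oxy]-2-{3-[(trimethylsilyl)methyl]but-3-en-1-yl}cyclopent-1-ene-1-carbaldehyde F1. F1 would then be closed by fluoride-triggered intramolecular 1,2-allylation of the aldehyde (Bu4N[Ph3SiF2], THF, 0 °C), an anionic allyl transfer that favours carbonyl addition, and this comes back to the route at 11.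

Step 4 (dienol ether). Deprotonation may occur at the ring methylene C1 instead of the methyl group, or the kinetic diene may equilibrate to the endocyclic, s-trans dienol ether, which cannot annulate. The fallback sets out from 6 and removes the regiochemical choice. Photodeconjugation of 6 (hν 350 nm, 1,2-dimethylimidazole 0.1 equiv, MeCN, 0 °C) proceeds by photoenolisation through 1,5-hydrogen transfer, which is geometrically possible only from the γ-methyl cis to the formyl group, and ketonisation would give the β,γ-unsaturated aldehyde (5R)-2-methylidene-5-(propan-2-yl)-5-[(triethylsilyl)oxy]cyclopentane-1-carbaldehyde F2 (C1 epimers). Enol silylation of its single α-hydrogen (TMSOTf, Et3N, Et2O, −78 °C) comes back to the route at 7.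

Step 7 (angular methyl). Conjugate addition at the fully substituted β-carbon may be slow, so that deprotonation of the doubly activated C5 methylene or attack from the wrong face competes. The fallback sets out from 12 and delivers the carbon intramolecularly by a silicon-tethered radical cyclisation. Desilylation (HF·pyridine, THF) would give the hydroxy enone (3R)-3-hydroxy-6-methylidene-3-(propan-2-yl)-2,3,5,6,7,8-hexahydroazulen-4(1H)-one F3. Silylation with (bromomethyl)chlorodimethylsilane and imidazole in DMF would give its (bromomethyl)dimethylsilyl ether F4. Bu3SnH and AIBN in benzene at 80 °C would trigger a 6-endo radical conjugate addition to C8a from the face of the C3 oxygen, giving the siloxane-bridged ketone F5 (C8a–CH2–SiMe2–O–C3, C3a epimers). Protodesilylation with TBAF in DMF at 60 °C would cleave the Si–C and Si–O bonds to leave the C8a methyl and the free C3 hydroxyl, which comes back to the route at 15; any material already conjugated simply runs ahead of step 9.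

Further compounds
F1 | step 5 | (5R)-5-(propan-2-yl)-5-[(triethylsilyl)oxy]-2-{3-[(trimethylsilyl)methyl]but-3-en-1-yl}cyclopent-1-ene-1-carbaldehyde | O=CC1=C(CCC(=C)C[Si](C)(C)C)CC[C@@]1(O[Si](CC)(CC)CC)C(C)C
F2 | step 4 | (5R)-2-methylidene-5-(propan-2-yl)-5-[(triethylsilyl)oxy]cyclopentane-1-carbaldehyde, C1 epimers | O=CC1C(=C)CC[C@@]1(O[Si](CC)(CC)CC)C(C)C
F3 | step 7 | (3R)-3-hydroxy-6-methylidene-3-(propan-2-yl)-2,3,5,6,7,8-hexahydroazulen-4(1H)-one | O=C1CC(=C)CCC2=C1[C@](O)(C(C)C)CC2
F4 | step 7 | (3R)-3-{[(bromomethyl)dimethylsilyl]oxy}-6-methylidene-3-(propan-2-yl)-2,3,5,6,7,8-hexahydroazulen-4(1H)-one | O=C1CC(=C)CCC2=C1[C@](O[Si](C)(C)CBr)(C(C)C)CC2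
F5 | step 7 | siloxane-bridged ketone with a C8a–CH2–Si(CH3)2–O–C3 bridge on the 6-methylidene-3-(propan-2-yl)octahydroazulen-4-one core, C3a epimers | C=C1CC(=O)C2[C@@]3(CC1)CC[C@@]2(O[Si](C)(C)C3)C(C)C
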